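The synthesis rests on the biaryl bond between C8 of ring A of the dihydroflavonol (the CH flanked by O7 and the ring oxygen O1) and C3′ of ring B of the apigenin unit (ortho to 4′-OH). Both carbons are innately nucleophilic phenol-type positions, so they are joined by a dehydrogenative cross-coupling with polarity reversal: PhI(OAc)2 turns the free 4′-phenol of 7-O-Cbz-apigenin into an aryloxy-λ3-iodane whose C3′ is electrophilic, and C8–H of 5,7,4′-tri-O-benzyl-(2R,3R)-aromadendrin attacks it. One operation unites both complete flavonoid halves without halide or boron handles; the chiral pool supplies both stereocenters, and one hydrogenolysis unmasks the target.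

Key step: step 3

Assumption: the biaryl axis (ortho substituents OH, ring O, OH and H) is taken as not configurationally fixed, since the target SMILES gives no axial descriptor; (2R,3R)-(+)-aromadendrin and apigenin are bought.

Step 1
Reactants: 1 (2R,3R)-(+)-aromadendrin
Product: 2 (2R,3R)-5,7-bis(benzyloxy)-2-[4-(benzyloxy)phenyl]-3-hydroxychroman-4-one (5,7,4′-tri-O-benzylaromadendrin)
Conditions: BnBr (3.5 equiv), K2CO3 (4 equiv), Bu4NI (cat.), DMF, Ar, rt then 45 °C
Reagents that add atoms: benzyl bromide, BrCc1ccccc1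
Why: Williamson ether synthesis on the three phenols (7-OH and 4′-OH react first, the chelated 5-OH on gentle warming) leaves the far less acidic secondary 3-OH free, and no stereocenter is made: both (2R,3R) centers come from the chiral pool and are guarded by exclusion of air, mild base and the thermodynamic preference for the 2,3-trans arrangement.

Step 2
Reactants: 3 apigenin
Product: 5 benzyl 5-hydroxy-2-(4-hydroxyphenyl)-4-oxo-4H-chromen-7-yl carbonate (7-O-Cbz-apigenin), via potassium 7-phenoxide of apigenin 4 (not isolated)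
Conditions: KOtBu (1.0 equiv), DMF, −20 °C; then CbzCl (1.0 equiv), −20 → 0 °C
Reagents that add atoms: benzyl chloroformate, O=C(Cl)OCc1ccccc1
Why: Selective O-acylation (carbonate formation) of a mono-phenoxide: one equivalent of KOtBu ionises the most acidic OH, the 7-OH para to the C4 carbonyl, the chelated 5-OH is inert and the 4′-OH stays free for the key step; no stereocenter is made.

Step 3
Reactants: 5 7-O-Cbz-apigenin; 2 5,7,4′-tri-O-benzyl-(2R,3R)-aromadendrin
Product: 8 benzyl 2-{3-[(2R,3R)-5,7-bis(benzyloxy)-2-(4-(benzyloxy)phenyl)-3-hydroxy-4-oxochroman-8-yl]-4-hydroxyphenyl}-5-hydroxy-4-oxo-4H-chromen-7-yl carbonate, via aryloxy-λ3-iodane 6 (not isolated), via cyclohexa-2,4-dienone adduct 7 (not isolated)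
Conditions: PhI(OAc)2 (1.0 equiv, slow addition), 2 (2 equiv, excess recovered), (CF3)2CHOH–CH2Cl2, −20 → 0 °C
Reagents that add atoms: none
Why: PhI(OAc)2 should exchange a ligand only with the 4′-OH of 5 (2 has no phenol, and the 5-OH of 5 is locked in its hydrogen bond to C4=O), giving aryloxy-λ3-iodane 6, a phenoxenium equivalent in which C3′/C5′ of ring B are electrophilic while the para carbon C1′ is blocked by the chromone. C8 of 2 attacks C3′ in a Friedel–Crafts sense with loss of PhI and acetate to give dienone 7, which tautomerises to the biaryl phenol 8. The closest known reaction type is the dehydrogenative phenol–arene cross-coupling in (CF3)2CHOH (trivalent-iodine, FeCl3/t-BuOOt-Bu or anodic variants), which joins para-substituted phenols at the ortho carbon to 1,3,5-trialkoxybenzenes. No ring is closed and no stereocenter is made: the sp3 carbon of 7 is lost on tautomerisation, the biaryl axis is not fixed, and C2/C3 of 2 meet neither base nor heat. The step needs cross- over self-coupling, C3′ over ring A of 5, and C8 over C6 of 2: the carbonate at O7 and the chelated carbonyl make ring A of 5 a poor nucleophile, the tri-O-alkylated ring A of 2 is the best π-nucleophile present and is used in excess, and C8 (between O7 and the ring oxygen) is less hindered than C6 (between two benzyloxy groups). The acceptor character of the para chromone makes the phenol of 5 harder to activate than the phenols usually used, which is the main risk of the step.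

Step 4
Reactants: 8 protected biflavonoid
Product: 9 (2R,3R)-8-[5-(5,7-dihydroxy-4-oxo-4H-chromen-2-yl)-2-hydroxyphenyl]-3,5,7-trihydroxy-2-(4-hydroxyphenyl)chroman-4-one (target)
Conditions: H2 (1 atm), 10% Pd/C, EtOAc–MeOH, rt
Reagents that add atoms: none
Why: Catalytic hydrogenolysis cleaves the three benzyl ethers and the benzyl carbonate (which then loses CO2) under neutral conditions that spare the flavone C2=C3 bond, both carbonyl groups and the base-sensitive trans-α-ketol, so the (2R,3R) centers are kept and no stereocenter is made.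

Compound list
1 | (2R,3R)-(+)-aromadendrin, (2R,3R)-3,5,7-trihydroxy-2-(4-hydroxyphenyl)chroman-4-one | O=C1c2c(O)cc(O)cc2O[C@H](c2ccc(O)cc2)[C@H]1O | starting material
2 | (2R,3R)-5,7-bis(benzyloxy)-2-[4-(benzyloxy)phenyl]-3-hydroxychroman-4-one | O=C1c2c(OCc3ccccc3)cc(OCc3ccccc3)cc2O[C@H](c2ccc(OCc3ccccc3)cc2)[C@H]1O | intermediate
3 | apigenin, 5,7-dihydroxy-2-(4-hydroxyphenyl)-4H-chromen-4-one | O=c1cc(-c2ccc(O)cc2)oc2cc(O)cc(O)c12 | starting material
4 | potassium 5-hydroxy-2-(4-hydroxyphenyl)-4-oxo-4H-chromen-7-olate (potassium 7-phenoxide of apigenin, not isolated) | O=c1cc(-c2ccc(O)cc2)oc2cc([O-])cc(O)c12.[K+] | intermediate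
5 | benzyl 5-hydroxy-2-(4-hydroxyphenyl)-4-oxo-4H-chromen-7-yl carbonate | O=c1cc(-c2ccc(O)cc2)oc2cc(OC(=O)OCc3ccccc3)cc(O)c12 | intermediate
6 | acetoxy(phenyl)-λ3-iodanyl ether of 5 at O4′ (aryloxy-λ3-iodane, not isolated) | CC(=O)OI(Oc1ccc(-c2cc(=O)c3c(O)cc(OC(=O)OCc4ccccc4)cc3o2)cc1)c1ccccc1 | intermediate
7 | 6-aryl-cyclohexa-2,4-dienone adduct, keto tautomer of 8 at ring B (sp3 carbon unassigned, not isolated) | O=C1c2c(OCc3ccccc3)cc(OCc3ccccc3)c(C3C=C(-c4cc(=O)c5c(O)cc(OC(=O)OCc6ccccc6)cc5o4)C=CC3=O)c2O[C@H](c2ccc(OCc3ccccc3)cc2)[C@H]1O | intermediate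
8 | benzyl 2-{3-[(2R,3R)-5,7-bis(benzyloxy)-2-(4-(benzyloxy)phenyl)-3-hydroxy-4-oxochroman-8-yl]-4-hydroxyphenyl}-5-hydroxy-4-oxo-4H-chromen-7-yl carbonate | O=C1c2c(OCc3ccccc3)cc(OCc3ccccc3)c(-c3cc(-c4cc(=O)c5c(O)cc(OC(=O)OCc6ccccc6)cc5o4)ccc3O)c2O[C@H](c2ccc(OCc3ccccc3)cc2)[C@H]1O | intermediate
9 | (2R,3R)-8-[5-(5,7-dihydroxy-4-oxo-4H-chromen-2-yl)-2-hydroxyphenyl]-3,5,7-trihydroxy-2-(4-hydroxyphenyl)chroman-4-one | O=C1c2c(O)cc(O)c(-c3cc(-c4cc(=O)c5c(O)cc(O)cc5o4)ccc3O)c2O[C@H](c2ccc(O)cc2)[C@H]1O | target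

Total step count: 4
Longest linear sequence: 3 steps (1 → 2 → 8 → 9, or 3 → 5 → 8 → 9)

Steps most likely to fail

Step 3 (key step). Activation of the acceptor-substituted phenol of 5 may be too slow. PhI(OAc)2 could then oxidise ring A of 2 directly, the more electron-rich product phenol could be over-oxidised, 5 could couple with itself, attack could occur at C6 instead of C8, or the α-ketol could be cleaved oxidatively. Fallback (known chemistry, Suzuki–Miyaura coupling; it sets out from 2 and comes back to the route at 9): iodination of 2 at C8 with N-iodosuccinimide (CF3CO2H cat., CH2Cl2, 0 °C) should give 8-iodo-5,7,4′-tri-O-benzylaromadendrin F1. Separately, commercial 1-[2,4-bis(benzyloxy)-6-hydroxyphenyl]ethanone (CC(=O)c1c(O)cc(OCc2ccccc2)cc1OCc1ccccc1) and 4-(benzyloxy)-3-bromobenzaldehyde (O=Cc1ccc(OCc2ccccc2)c(Br)c1) are condensed (KOH, EtOH, rt, Claisen–Schmidt) to the 2′-hydroxychalcone F2. F2 is cyclised oxidatively (I2 cat., DMSO, 120 °C) to 3′-bromo-5,7,4′-tri-O-benzylapigenin F3, which is borylated (B2pin2, PdCl2(dppf), KOAc, dioxane, 90 °C) to the pinacol boronate F4. Cross-coupling of F1 with F4 (Pd(OAc)2, SPhos, K3PO4, toluene–H2O, 60 °C) should give the hexa-O-benzyl biflavonoid F5, and hydrogenolysis under the conditions of step 4 gives 9.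

Step 2. Site selectivity may be poor: the less stabilised 4′-phenoxide, although present in small amount, is the more nucleophilic and may drain the mono-anion equilibrium, giving acylation at O4′, double acylation or carbonate migration on work-up. Fallback (protect O4′ first, using exactly this higher nucleophilicity; it sets out from 3 and comes back at 5): the dianion of 3 (KOtBu 2.1 equiv, DMF, 0 °C) is alkylated with one equivalent of 4-methoxybenzyl chloride to give 4′-O-(4-methoxybenzyl)apigenin F6. Its only non-chelated OH is then acylated (CbzCl, K2CO3, acetone, 0 °C) to the 7-O-Cbz-4′-O-PMB derivative F7, and the PMB ether is removed under acid with a cation trap (CF3CO2H, Et3SiH, CH2Cl2, 0 °C) to give 5.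

Step 1. The slow etherification of the chelated 5-OH may allow base-induced enolisation or opening of ring C (loss of configuration at C2 and C3, ring contraction) and aerial dehydrogenation to the flavonol. Fallback (enantioselective construction in place of the chiral pool; it does not set out from a numbered compound but replaces 1, and it comes back to the route at 2): commercial 1-[2,4-bis(benzyloxy)-6-hydroxyphenyl]ethanone (CC(=O)c1c(O)cc(OCc2ccccc2)cc1OCc1ccccc1) is protected (MOMCl, NaH, DMF, 0 °C) as the MOM ether F8. F8 is condensed with commercial 4-(benzyloxy)benzaldehyde (O=Cc1ccc(OCc2ccccc2)cc1) (KOH, EtOH–THF, rt) to the (E)-chalcone F9. Juliá–Colonna epoxidation (poly-L-leucine, urea·H2O2, DBU, THF) should give the (2R,3S)-epoxy ketone F10. Acid (HCl, MeOH–THF, 40 °C) removes the MOM group, and the freed phenol opens the epoxide 6-endo at the benzylic carbon with inversion, which gives the trans-(2R,3R)-dihydroflavonol 2.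

Further compounds
F1 | step 3 | (2R,3R)-5,7-bis(benzyloxy)-2-[4-(benzyloxy)phenyl]-3-hydroxy-8-iodochroman-4-one | O=C1c2c(OCc3ccccc3)cc(OCc3ccccc3)c(I)c2O[C@H](c2ccc(OCc3ccccc3)cc2)[C@H]1O
F2 | step 3 | (E)-1-[2,4-bis(benzyloxy)-6-hydroxyphenyl]-3-[4-(benzyloxy)-3-bromophenyl]prop-2-en-1-one | O=C(/C=C/c1ccc(OCc2ccccc2)c(Br)c1)c1c(O)cc(OCc2ccccc2)cc1OCc1ccccc1
F3 | step 3 | 5,7-bis(benzyloxy)-2-[4-(benzyloxy)-3-bromophenyl]-4H-chromen-4-one | O=c1cc(-c2ccc(OCc3ccccc3)c(Br)c2)oc2cc(OCc3ccccc3)cc(OCc3ccccc3)c12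
F4 | step 3 | 5,7-bis(benzyloxy)-2-[4-(benzyloxy)-3-(4,4,5,5-tetramethyl-1,3,2-dioxaborolan-2-yl)phenyl]-4H-chromen-4-one | CC1(C)OB(c2cc(-c3cc(=O)c4c(OCc5ccccc5)cc(OCc5ccccc5)cc4o3)ccc2OCc2ccccc2)OC1(C)C
F5 | step 3 | (2R,3R)-5,7-bis(benzyloxy)-8-{2-(benzyloxy)-5-[5,7-bis(benzyloxy)-4-oxo-4H-chromen-2-yl]phenyl}-2-[4-(benzyloxy)phenyl]-3-hydroxychroman-4-one | O=C1c2c(OCc3ccccc3)cc(OCc3ccccc3)c(-c3cc(-c4cc(=O)c5c(OCc6ccccc6)cc(OCc6ccccc6)cc5o4)ccc3OCc3ccccc3)c2O[C@H](c2ccc(OCc3ccccc3)cc2)[C@H]1O
F6 | step 2 | 5,7-dihydroxy-2-{4-[(4-methoxybenzyl)oxy]phenyl}-4H-chromen-4-one | COc1ccc(COc2ccc(-c3cc(=O)c4c(O)cc(O)cc4o3)cc2)cc1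
F7 | step 2 | benzyl 5-hydroxy-2-{4-[(4-methoxybenzyl)oxy]phenyl}-4-oxo-4H-chromen-7-yl carbonate | COc1ccc(COc2ccc(-c3cc(=O)c4c(O)cc(OC(=O)OCc5ccccc5)cc4o3)cc2)cc1
F8 | step 1 | 1-[2,4-bis(benzyloxy)-6-(methoxymethoxy)phenyl]ethanone | CC(=O)c1c(OCOC)cc(OCc2ccccc2)cc1OCc1ccccc1
F9 | step 1 | (E)-1-[2,4-bis(benzyloxy)-6-(methoxymethoxy)phenyl]-3-[4-(benzyloxy)phenyl]prop-2-en-1-one | COCOc1cc(OCc2ccccc2)cc(OCc2ccccc2)c1C(=O)/C=C/c1ccc(OCc2ccccc2)cc1
F10 | step 1 | [(2R,3S)-3-(4-(benzyloxy)phenyl)oxiran-2-yl][2,4-bis(benzyloxy)-6-(methoxymethoxy)phenyl]methanone | COCOc1cc(OCc2ccccc2)cc(OCc2ccccc2)c1C(=O)[C@@H]1O[C@H]1c1ccc(OCc2ccccc2)cc1
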